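## Analysis of the target

The target 32 is a bicyclic diterpenoid of the labdane type in the enantiomeric series, (2R,5R,9R,10R,13Z). It is a trans-fused decalin (ring A = C1–C5 and C10; ring B = C5–C10) carrying a C2 hydroxyl, the C4 gem-dimethyl group, the C10 methyl group, an exocyclic C8=C17 methylene and, on C9, the six-carbon chain C11–C16.

C5 and C10 define the trans ring fusion. The C9 chain is equatorial and cis to the C10 methyl (H-9 cis to H-5). The C2 hydroxyl is equatorial and trans to the C10 methyl. The fifth stereo-element is the C13=C14 bond, in which the acetoxymethyl carbon C16 is cis to the carboxyl carbon C15.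

The sensitive part is this (Z)-γ-acetoxy enoic acid. Loss or migration of the acetyl group opens the way to the butenolide, so C15 cannot be released from an ester with base. The 1,1-disubstituted C8=C17 alkene migrates under strong acid and can trap a C12 oxygen.

The difficulties are steric and stereochemical:
- C5 lies between two fully substituted carbons (C4 and C10).
- A hydride attacks a C2 ketone from the open face and gives the axial alcohol.
- C9 sits beside the C10 quaternary centre, where the usual equatorial preference is eroded.
- C13 bears two CH2 groups, so a carbonyl olefination cannot fix its geometry.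

The route rests on one feature of ring A. The segment C1–C2(O)–C3–C4(CH3)2 has the skeleton and oxidation pattern of mesityl oxide (1), and the C2 oxygen is 1,4 to C5. Ring A is therefore the cycloadduct of the 2-silyloxydiene C1=C2–C3=C4 (2) with a C5=C10 enal (8) that supplies C6 as the formyl group, the C10 methyl and C7–C9 as a masked 2-oxopropyl arm. This forms both bonds to the quaternary carbons, C1–C10 and C4–C5, in one step.

## Retrosynthetic reasoning

**C15 oxidation level (32 ← 31 ← 30 ← 29).** No C–C bond is cut. The carboxyl group is made last by two mild oxidations of an allylic alcohol, because a C15 ester could only be cleaved under conditions that endanger the cis acetate. The forward steps must oxidise the primary allylic alcohol beside the free C2 carbinol without isomerising C13=C14.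

**C12–C13 (29 ← 28 ← 21 + 25).** The sp3–sp2 bond C12–C13 is cut. This separates the decalin from a four-carbon piece whose alkene geometry can be fixed in a small molecule. A cut at C13=C14 would need olefination of a ketone flanked by two similar CH2 groups. The forward reaction is a B-alkyl Suzuki–Miyaura coupling with retention of the vinyl geometry. The acetyl group is added only afterwards (28 → 29), so no allylic ester is present during the coupling.

**Side-chain piece (25 ← 24 ← 23 ← 22).** The C–I bond comes from a C–Sn bond with retention. Syn-hydrostannation of the symmetrical alkyne 22 sets the geometry with no regiochemical question. The two hydroxyls are then told apart by the bulk of the tin group.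

**C2 carbinol and C12 iodide (21 ← 20 ← 19 ← 18).** The C2 alcohol comes from the ketone by dissolving-metal reduction, which gives the thermodynamic equatorial epimer. This is placed where nothing else is reducible, after C8 has become the alkene. The primary C12 hydroxyl is then converted into the iodide in the presence of the doubly neopentyl C2 carbinol.

**C8=C17 (18 ← 17 ← 16).** The exocyclic alkene comes from the C8 ketone by a non-basic methylenation, so that C9 is not epimerised. One desilylation then frees the C2 ketone and the C12 hydroxyl.

**C9–C11 (16 ← 15 ← 13 ← 11 + 12).** The bond C9–C11 is cut as an aldol addition of the α′-enolate of enone 11. The C6=C7 bond blocks enolisation towards C7 and the silyl enol ether hides C2. Dehydration to the C9=C11 alkylidene and hydrogenation deliver H-9 from the face opposite the C10 methyl. C9 is thus set under kinetic control. A direct alkylation would bring the electrophile in on that same open face and give the wrong epimer, and equilibration at C9 is not reliable.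

**Ring B (11 ← 10 ← 9).** The C6=C7 bond is cut as an intramolecular aldol condensation of the C7 methyl ketone onto the C6 aldehyde. The trans relation of C6 and C9 in 9 becomes the trans ring fusion.

**Ring A (9 ← 2 + 8).** Both bonds to the quaternary carbons, C1–C10 and C4–C5, are cut in a [4+2] sense. This is the only disconnection that removes the whole congested C4–C5–C10 triad at once, and it leads to two small achiral partners. The forward step must join a hindered diene and a β,β-disubstituted enal with control of regiochemistry, of the C5/C10 relation and of absolute configuration.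

**Partners (8 ← 7 ← 6 ← 4 + 5, 4 ← 3; 2 ← 1).** The enal comes from monoketalised 3 by Horner–Wadsworth–Emmons olefination with 5, reduction and allylic oxidation. The diene is the kinetic silyl dienol ether of 1.

## Alternatives that were turned down

**Alternative 1:** photocycloaddition followed by cyclobutane cleavage.
- Disconnection: C9–C10 and a sacrificial C1–C11 bond across the C1=C10 double bond of the ring A enone A2, which already holds the C2 ketone, the gem-dimethyl group and the C5 chain (C6–C8 and C17).
- Key step: irradiation of A2 with allene A3 gives the methylenecyclobutane A1, with C10 quaternary and the facial sense taken from C5.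
- For: an excited-state [2+2] addition is largely indifferent to crowding at C10 and is established chemistry. On the certainty of making the C10 quaternary centre it is stronger than the chosen step.
- Against: one of the two new bonds must be broken again, by alkene cleavage and fragmentation of the resulting strained 1,3-dicarbonyl. C11 then emerges at the carboxyl level and must be reduced and extended. Ring B has to be closed by an aldol onto the C8 methyl ketone, and the tertiary carbinol must be dehydrated to the exocyclic C8=C17 isomer against conjugation. The C5 stereocentre of A2 must first be made enantioselectively beside a quaternary carbon.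
- Comparison: the chosen strategy keeps both bonds it forms, sets C5 and C10 together, and reaches C8 as a ketone that is methylenated directly, which saves the fragmentation and redox steps.

**Alternative 2:** intramolecular Diels–Alder reaction of an open-chain trienal.
- Disconnection: C5–C10 and C8–C9 of ring B in the trienal A5, in which the C1–C4 tether links a C5–C8 dienol silyl ether to the C9=C10 enal.
- Key step: heating A5 gives the octalin aldehyde A4, closing both rings and setting C5, C8, C9 and C10.
- For: it sets four stereocentres in one step, against two in the chosen step. Intramolecularity helps to overcome the hindrance at C10. The absolute configuration comes from the single C2 carbinol and not from an unproven catalyst. On these three points it is stronger.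
- Against: A5 is a long and labile substrate, with an acid-sensitive dienol ether, an isomerisable trisubstituted enal and a quaternary carbon in the tether, so many linear steps are invested before the uncertain step. Control of ring fusion and facial sense by a remote C2 substituent is not secure. A4 still needs reduction of C6=C7, conversion of the C8 silyl ether into the methylene group, and growth of the whole chain from an epimerisable C9 aldehyde.
- Comparison: the downstream length is similar. The chosen strategy offers partners made in one and four steps, so its risky step is tested early and cheaply.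

**Alternative 3:** conjugate addition and enolate alkylation on a ring B enone.
- Disconnection: C9–C11 and C1–C10 on the enantiopure enone A7.
- Key step: a copper-mediated addition of the Grignard reagent A8 to C9, anti to the C8 silyloxy group, followed by alkylation of the enolate at C10 with the bromoketone A9, gives A6.
- For: this is established chemistry with substrate-based stereocontrol, and it sets C9 kinetically. On certainty of the key step and on absolute control it is stronger.
- Against: the hindered α-methyl enolate must be alkylated by an enolisable α-bromo enone, where proton transfer competes. The most congested bond, C4–C5, is postponed to a late ring A closure onto the C5 carbonyl, which leaves a tertiary oxygen at C5 to be removed with control of configuration. The acetal chain of A6 must still be converted into the trisubstituted alkene, and C8 into the methylene group.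
- Comparison: the chosen strategy makes C4–C5 and C1–C10 together at the outset, when little material is invested, at the price of a less certain single step.

Key step: step 6

Assumption: the face exposed by the (S)-oxazaborolidinium ion is assigned from the usual formyl C–H···O binding model for s-trans enals; if the sense proves opposite, the (R)-catalyst takes its place without other change.

## Route

Step 1
Reactants: 1 mesityl oxide
Product: 2 triisopropyl[(4-methylpenta-1,3-dien-2-yl)oxy]silane
Conditions: LiN(i-Pr)2, THF, −78 °C; TIPSOTf, −78 to 0 °C
Reagents that add atoms: triisopropylsilyl triflate, CC(C)[Si](C(C)C)(C(C)C)OS(=O)(=O)C(F)(F)F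
Why: Kinetic deprotonation of the enone at the acetyl methyl gives the cross-conjugated lithium dienolate, which is O-silylated; the bulky silyl group makes the dienol ether robust towards acid.

Step 2
Reactants: 3 acetylacetone
Product: 4 1-(2-methyl-1,3-dioxolan-2-yl)propan-2-one
Conditions: ethylene glycol (1 equiv), TsOH·H2O (cat.), benzene, reflux, Dean–Stark trap
Reagents that add atoms: ethylene glycol, OCCO
Why: Acid-catalysed ketalisation with one equivalent of diol gives mainly the monoketal, which is separated from diketone and bisketal by distillation.

Step 3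
Reactants: 4 1-(2-methyl-1,3-dioxolan-2-yl)propan-2-one; 5 triethyl phosphonoacetate
Product: 6 ethyl (E)-3-methyl-4-(2-methyl-1,3-dioxolan-2-yl)but-2-enoate
Conditions: NaH, THF, 0 °C to reflux
Reagents that add atoms: none
Why: Horner–Wadsworth–Emmons olefination of the methyl ketone, as with other β-keto acetals; the (E) isomer (ester trans to the ketal arm) should predominate and is separated from the (Z) isomer by chromatography.

Step 4
Reactants: 6 ethyl (E)-3-methyl-4-(2-methyl-1,3-dioxolan-2-yl)but-2-enoate
Product: 7 (E)-3-methyl-4-(2-methyl-1,3-dioxolan-2-yl)but-2-en-1-ol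
Conditions: i-Bu2AlH (2.2 equiv), CH2Cl2, −78 to 0 °C; aq. potassium sodium tartrate
Reagents that add atoms: none
Why: 1,2-Reduction of the enoate to the allylic alcohol; the ketal and the alkene geometry are untouched.

Step 5
Reactants: 7 (E)-3-methyl-4-(2-methyl-1,3-dioxolan-2-yl)but-2-en-1-ol
Product: 8 (E)-3-methyl-4-(2-methyl-1,3-dioxolan-2-yl)but-2-enal
Conditions: activated MnO2, CH2Cl2, 25 °C
Reagents that add atoms: none
Why: Neutral allylic oxidation that should neither isomerise the trisubstituted alkene nor open the β-positioned dioxolane.

Step 6
Reactants: 2 triisopropyl[(4-methylpenta-1,3-dien-2-yl)oxy]silane; 8 (E)-3-methyl-4-(2-methyl-1,3-dioxolan-2-yl)but-2-enal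
Product: 9 (1S,6S)-2,2,6-trimethyl-6-[(2-methyl-1,3-dioxolan-2-yl)methyl]-4-[(triisopropylsilyl)oxy]cyclohex-3-ene-1-carbaldehyde
Conditions: (S)-3,3-diphenyl-1-(2-methylphenyl)tetrahydro-1H,3H-pyrrolo[1,2-c][1,3,2]oxazaborole (0.3 equiv), HNTf2 (0.25 equiv), 2 (2.5 equiv), CH2Cl2, −78 to −40 °C; Et3N quench
Reagents that add atoms: none
Why: Proposed new method: a Lewis acid-catalysed [4+2] cycloaddition in which the protonated oxazaborolidine binds the formyl oxygen of s-trans 8, the open diene terminus C1 attacks the activated, fully substituted β-carbon C10 and the gem-dimethyl terminus C4 then closes onto the α-carbon C5 in a strongly asynchronous, Mukaiyama–Michael-like transition state; the closest known reaction types are oxazaborolidinium-catalysed Diels–Alder reactions of 2-silyloxybutadienes with simpler enals and the AlBr3/AlMe3-promoted cycloaddition of hindered 2-silyloxydienes with β,β-disubstituted enones, neither of which has joined two partners this congested enantioselectively. Ring A closes as the six-membered cycloadduct ring, both new bonds (C1–C10 and C4–C5) being ring bonds and C2=C3 remaining as the silyl enol ether. Regiochemistry follows the polarisation of the partners (nucleophilic enol ether carbon C1 to the electrophilic β-carbon), which also pairs each hindered atom with an unhindered one. The C5/C10 relation (formyl cis to the C10 methyl, trans to the ketal arm) is fixed by suprafacial addition to the (E)-alkene of 8, provided ring closure outruns bond rotation in any zwitterionic intermediate. The absolute configuration is controlled by the catalyst, whose aryl group should shield the C5-Si/C10-Re face so that the diene adds to the C5-Re/C10-Si face. Endo or exo orientation creates no stereocentre, since neither diene terminus carries a stereogenic substituent. The step needs activation of the aldehyde in preference to the dioxolane, which the bulky cationic boron acid at low temperature should provide, and conjugate rather than 1,2-engagement of the enal, which the formyl-bound, s-trans geometry favours.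

Step 7
Reactants: 9 (1S,6S)-2,2,6-trimethyl-6-[(2-methyl-1,3-dioxolan-2-yl)methyl]-4-[(triisopropylsilyl)oxy]cyclohex-3-ene-1-carbaldehyde
Product: 11 (4aS,8aS)-5,5,8a-trimethyl-7-[(triisopropylsilyl)oxy]-4a,5,8,8a-tetrahydronaphthalen-2(1H)-one, via keto aldehyde 10 (not isolated)
Conditions: a) PPTS (0.2 equiv), acetone/H2O (40:1), 50 °C; b) KOt-Bu (0.3 equiv), t-BuOH/THF, 0 to 25 °C
Reagents that add atoms: water, O
Why: Ketal exchange into acetone under weak acid frees the C8 methyl ketone, while the hindered triisopropylsilyl enol ether (protonation would have to occur at C3 beside the quaternary C4) should survive; the methyl ketone enolate (C7) then adds to the neopentyl aldehyde C6 and the aldol eliminates (intramolecular aldol condensation), closing ring B as the six-membered enone. The trans fusion is carried over from 9 and is also the thermodynamically preferred fusion should C5 equilibrate.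

Step 8
Reactants: 11 (4aS,8aS)-5,5,8a-trimethyl-7-[(triisopropylsilyl)oxy]-4a,5,8,8a-tetrahydronaphthalen-2(1H)-one; 12 (tert-butyldimethylsilyloxy)acetaldehyde
Product: 13 C9 aldol adduct, 1-[2-(tert-butyldimethylsilyloxy)-1-hydroxyethyl] derivative of 11 (mixture of diastereomers at C9 and C11, C5 and C10 as in 11)
Conditions: LiN(i-Pr)2 (1.1 equiv), THF, −78 °C; 12, −78 °C; aq. NH4Cl at −78 °C
Reagents that add atoms: none
Why: Kinetic deprotonation of the enone gives the cross-conjugated α′-enolate at C9 only, since C7 is vinylic and C2 is masked; its aldol addition to the unhindered aldehyde forms C9–C11. Both new stereocentres are erased in the next two steps.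

Step 9
Reactants: 13 C9 aldol adduct
Product: 15 (Z)-C9=C11 alkylidene dienone, 1-[2-(tert-butyldimethylsilyloxy)ethylidene] derivative of 11, via mesylate 14 (not isolated)
Conditions: MsCl, Et3N, CH2Cl2, 0 °C; then DBU, 0 to 25 °C
Reagents that add atoms: none
Why: Mesylation and E1cB elimination through the C8 enolate give the conjugated exocyclic enone; the isomer with C12 turned towards the carbonyl, away from the C10 quaternary centre, should dominate, and either isomer serves in step 10.

Step 10
Reactants: 15 (Z)-C9=C11 alkylidene dienone
Product: 16 C8 ketone with the 9-[2-(tert-butyldimethylsilyloxy)ethyl] chain cis to the C10 methyl (trans-fused; C2=C3 silyl enol ether retained)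
Conditions: H2 (1 atm), 10% Pd/C, EtOAc, 25 °C
Reagents that add atoms: none
Why: Heterogeneous hydrogenation of both conjugated C=C bonds; hydrogen reaches C9 from the face opposite the axial C10 methyl, so H-9 ends cis to H-5 and the chain equatorial, under kinetic control. The electron-rich, hindered silyl enol ether should not be reduced under these neutral conditions.

Step 11
Reactants: 16 C8 ketone with the 9-(2-silyloxyethyl) chain
Product: 17 8(17)-methylene compound (C2=C3 triisopropylsilyl enol ether, C12 tert-butyldimethylsilyl ether)
Conditions: Cp2TiMe2 (3 equiv), toluene, 70 °C, dark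
Reagents that add atoms: dimethyltitanocene, C[Ti](C)(C1C=CC=C1)C1C=CC=C1
Why: Carbonyl methylenation by the titanium methylidene generated on heating (tetravalent titanium); the reagent is non-basic, so the C9 stereocentre, whose equilibrium position is uncertain, is not epimerised before C8 becomes sp2 for good.

Step 12
Reactants: 17 8(17)-methylene compound
Product: 18 (5R,9R,10R)-12-hydroxy-13,14,15,16-tetranorlabd-8(17)-en-2-one
Conditions: Bu4NF (3 equiv), THF, 0 to 25 °C
Reagents that add atoms: none
Why: Fluoride cleaves both Si–O bonds; the enolate released from the silyl enol ether is protonated to the C2 ketone and the C12 alcohol is freed, with no stereocentre involved.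

Step 13
Reactants: 18 (5R,9R,10R)-12-hydroxy-13,14,15,16-tetranorlabd-8(17)-en-2-one
Product: 19 (2R,5R,9R,10R)-13,14,15,16-tetranorlabd-8(17)-ene-2,12-diol
Conditions: Li, NH3(l)/THF, EtOH, −78 °C; NH4Cl
Reagents that add atoms: none
Why: Dissolving-metal reduction of the ketone gives the thermodynamically preferred equatorial alcohol, trans to the C10 methyl, as with other ketones flanked by two syn-axial methyl groups; a hydride would attack from the open face and give the axial epimer. The isolated alkene is inert.

Step 14
Reactants: 19 (2R,5R,9R,10R)-13,14,15,16-tetranorlabd-8(17)-ene-2,12-diol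
Product: 20 (2R,5R,9R,10R)-12-iodo-13,14,15,16-tetranorlabd-8(17)-en-2-ol
Conditions: PPh3, imidazole, I2, CH2Cl2, 0 °C (reagent preformed, 19 added last)
Reagents that add atoms: iodine, II
Why: Appel-type iodination by SN2 displacement at the primary C12 only; the C2 carbinol lies between two neopentyl carbons and cannot be displaced. Preforming the phosphonium reagent leaves no free iodine for iodoetherification of the C8=C17 alkene.

Step 15
Reactants: 20 (2R,5R,9R,10R)-12-iodo-13,14,15,16-tetranorlabd-8(17)-en-2-ol
Product: 21 triethylsilyl ether of 20 at C2
Conditions: TESOTf, 2,6-lutidine, CH2Cl2, −78 °C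
Reagents that add atoms: triethylsilyl triflate, CC[Si](CC)(CC)OS(=O)(=O)C(F)(F)F
Why: Fast silylation of the secondary alcohol at low temperature with a non-nucleophilic base, which leaves the primary iodide untouched.

Step 16
Reactants: 22 but-2-yne-1,4-diol
Product: 23 (E)-2-(tributylstannyl)but-2-ene-1,4-diol
Conditions: Bu3SnH (1.1 equiv), PdCl2(PPh3)2 (2 mol %), THF, 25 °C
Reagents that add atoms: tributyltin hydride, CCCC[SnH](CCCC)CCCC
Why: Palladium-catalysed syn-hydrostannation of the symmetrical alkyne; tin and hydrogen add cis, so the two hydroxymethyl groups end cis to each other and no regiochemical question arises.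

Step 17
Reactants: 23 (E)-2-(tributylstannyl)but-2-ene-1,4-diol
Product: 24 (E)-4-[(tert-butyldimethylsilyl)oxy]-2-(tributylstannyl)but-2-en-1-ol
Conditions: TBSCl (1.0 equiv), imidazole, CH2Cl2, −20 °C
Reagents that add atoms: tert-butyldimethylsilyl chloride, CC(C)(C)[Si](C)(C)Cl
Why: Kinetic monosilylation; the hydroxymethyl group on the tin-bearing carbon is screened by the geminal tributylstannyl group, so the remote hydroxyl (the future C15 oxygen) should react first. Regioisomer and bis-silyl ether are removed by chromatography.

Step 18
Reactants: 24 (E)-4-[(tert-butyldimethylsilyl)oxy]-2-(tributylstannyl)but-2-en-1-ol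
Product: 25 (E)-4-[(tert-butyldimethylsilyl)oxy]-2-iodobut-2-en-1-ol
Conditions: I2, CH2Cl2, 0 °C
Reagents that add atoms: iodine, II
Why: Iododestannylation at the vinyl carbon with retention of configuration.

Step 19
Reactants: 21 triethylsilyl ether of 20; 25 (E)-4-[(tert-butyldimethylsilyl)oxy]-2-iodobut-2-en-1-ol
Product: 28 (2R,5R,9R,10R,13Z)-15-[(tert-butyldimethylsilyl)oxy]-2-[(triethylsilyl)oxy]labda-8(17),13-dien-16-ol, via alkyllithium 26 (not isolated), via lithium borate 27 (not isolated)
Conditions: a) t-BuLi (2.1 equiv), Et2O, −78 °C; 9-MeO-9-BBN, THF, −78 to 25 °C; b) 25, PdCl2(dppf) (5 mol %), AsPh3, K3PO4 (3 M aq.), DMF, 25 °C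
Reagents that add atoms: none
Why: Iodine–lithium exchange and capture by the borinate give a B-alkyl borate that transmetalates directly in a B-alkyl Suzuki–Miyaura coupling; the vinyl iodide reacts with retention, so C12 ends trans to C15 and C16 cis to C15. The free allylic hydroxyl is tolerated and no allylic ester is exposed to zerovalent palladium.

Step 20
Reactants: 28 (13Z)-15-silyloxy-2-silyloxylabda-8(17),13-dien-16-ol
Product: 29 (2R,5R,9R,10R,13Z)-16-acetoxy-15-[(tert-butyldimethylsilyl)oxy]-2-[(triethylsilyl)oxy]labda-8(17),13-diene
Conditions: Ac2O, pyridine, DMAP (cat.), CH2Cl2, 0 °C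
Reagents that add atoms: acetic anhydride, CC(=O)OC(C)=O
Why: Acylation of the only free hydroxyl places the acetate on C16.

Step 21
Reactants: 29 16-acetoxy-15,2-bis(silyloxy)labda-8(17),13-diene
Product: 30 (2R,5R,9R,10R,13Z)-16-acetoxylabda-8(17),13-diene-2,15-diol
Conditions: HF·pyridine, pyridine, THF, 0 to 25 °C
Reagents that add atoms: none
Why: Buffered acidic desilylation removes both silyl ethers; under these non-basic conditions the acetate should not migrate to the cis C15 hydroxyl and the exocyclic alkene should not move.

Step 22
Reactants: 30 (13Z)-16-acetoxylabda-8(17),13-diene-2,15-diol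
Product: 31 (2R,5R,9R,10R,13Z)-16-acetoxy-2-hydroxylabda-8(17),13-dien-15-al
Conditions: activated MnO2, CH2Cl2, 25 °C
Reagents that add atoms: none
Why: Selective oxidation of the allylic primary alcohol; the saturated secondary C2 alcohol is not oxidised and the trisubstituted (Z)-enal should keep its geometry under neutral conditions.

Step 23
Reactants: 31 (13Z)-16-acetoxy-2-hydroxylabda-8(17),13-dien-15-al
Product: 32 (2R,5R,9R,10R,13Z)-16-acetoxy-2-hydroxylabda-8(17),13-dien-15-oic acid (target)
Conditions: NaClO2, NaH2PO4, 2-methyl-2-butene, t-BuOH/H2O, 0 to 25 °C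
Reagents that add atoms: sodium chlorite, [Na+].[O-]Cl=O
Why: Pinnick oxidation of the enal to the acid at buffered pH, with the scavenger protecting the C8=C17 alkene from hypochlorite; the acid is released without any ester cleavage, so the cis acetate is never exposed to base.

## Compound list

1 | mesityl oxide | CC(C)=CC(C)=O | starting material
2 | triisopropyl[(4-methylpenta-1,3-dien-2-yl)oxy]silane | C=C(O[Si](C(C)C)(C(C)C)C(C)C)C=C(C)C | intermediate
3 | acetylacetone | CC(=O)CC(C)=O | starting material
4 | 1-(2-methyl-1,3-dioxolan-2-yl)propan-2-one | CC(=O)CC1(C)OCCO1 | intermediate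
5 | triethyl phosphonoacetate | CCOC(=O)CP(=O)(OCC)OCC | starting material
6 | ethyl (E)-3-methyl-4-(2-methyl-1,3-dioxolan-2-yl)but-2-enoate | CCOC(=O)/C=C(\C)CC1(C)OCCO1 | intermediate
7 | (E)-3-methyl-4-(2-methyl-1,3-dioxolan-2-yl)but-2-en-1-ol | OC/C=C(\C)CC1(C)OCCO1 | intermediate
8 | (E)-3-methyl-4-(2-methyl-1,3-dioxolan-2-yl)but-2-enal | O=C/C=C(\C)CC1(C)OCCO1 | intermediate
9 | (1S,6S)-2,2,6-trimethyl-6-[(2-methyl-1,3-dioxolan-2-yl)methyl]-4-[(triisopropylsilyl)oxy]cyclohex-3-ene-1-carbaldehyde | O=C[C@@H]1C(C)(C)C=C(O[Si](C(C)C)(C(C)C)C(C)C)C[C@@]1(C)CC2(C)OCCO2 | intermediate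
10 | (1S,6S)-2,2,6-trimethyl-6-(2-oxopropyl)-4-[(triisopropylsilyl)oxy]cyclohex-3-ene-1-carbaldehyde | O=C[C@@H]1C(C)(C)C=C(O[Si](C(C)C)(C(C)C)C(C)C)C[C@@]1(C)CC(C)=O | intermediate (not isolated)
11 | (4aS,8aS)-5,5,8a-trimethyl-7-[(triisopropylsilyl)oxy]-4a,5,8,8a-tetrahydronaphthalen-2(1H)-one | O=C1C=C[C@@H]2C(C)(C)C=C(O[Si](C(C)C)(C(C)C)C(C)C)C[C@@]2(C)C1 | intermediate
12 | (tert-butyldimethylsilyloxy)acetaldehyde | O=CCO[Si](C)(C)C(C)(C)C | starting material
13 | C9 aldol adduct of 11 and 12 (diastereomers at C9 and C11) | O=C1C=C[C@@H]2C(C)(C)C=C(O[Si](C(C)C)(C(C)C)C(C)C)C[C@@]2(C)C1C(O)CO[Si](C)(C)C(C)(C)C | intermediate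
14 | C11 methanesulfonate of 13 | O=C1C=C[C@@H]2C(C)(C)C=C(O[Si](C(C)C)(C(C)C)C(C)C)C[C@@]2(C)C1C(OS(C)(=O)=O)CO[Si](C)(C)C(C)(C)C | intermediate (not isolated)
15 | (Z)-C9=C11 alkylidene dienone | O=C1C=C[C@@H]2C(C)(C)C=C(O[Si](C(C)C)(C(C)C)C(C)C)C[C@@]2(C)/C1=C/CO[Si](C)(C)C(C)(C)C | intermediate
16 | C8 ketone with 9-(2-silyloxyethyl) chain cis to the C10 methyl | O=C1CC[C@@H]2C(C)(C)C=C(O[Si](C(C)C)(C(C)C)C(C)C)C[C@@]2(C)[C@@H]1CCO[Si](C)(C)C(C)(C)C | intermediate
17 | 8(17)-methylene compound (C2=C3 silyl enol ether, C12 silyl ether) | C=C1CC[C@@H]2C(C)(C)C=C(O[Si](C(C)C)(C(C)C)C(C)C)C[C@@]2(C)[C@@H]1CCO[Si](C)(C)C(C)(C)C | intermediate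
18 | (5R,9R,10R)-12-hydroxy-13,14,15,16-tetranorlabd-8(17)-en-2-one | C=C1CC[C@@H]2C(C)(C)CC(=O)C[C@@]2(C)[C@@H]1CCO | intermediate
19 | (2R,5R,9R,10R)-13,14,15,16-tetranorlabd-8(17)-ene-2,12-diol | C=C1CC[C@@H]2C(C)(C)C[C@@H](O)C[C@@]2(C)[C@@H]1CCO | intermediate
20 | (2R,5R,9R,10R)-12-iodo-13,14,15,16-tetranorlabd-8(17)-en-2-ol | C=C1CC[C@@H]2C(C)(C)C[C@@H](O)C[C@@]2(C)[C@@H]1CCI | intermediate
21 | 2-O-triethylsilyl ether of 20 | C=C1CC[C@@H]2C(C)(C)C[C@@H](O[Si](CC)(CC)CC)C[C@@]2(C)[C@@H]1CCI | intermediate
22 | but-2-yne-1,4-diol | OCC#CCO | starting material
23 | (E)-2-(tributylstannyl)but-2-ene-1,4-diol | OC/C=C(/[Sn](CCCC)(CCCC)CCCC)CO | intermediate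
24 | (E)-4-[(tert-butyldimethylsilyl)oxy]-2-(tributylstannyl)but-2-en-1-ol | CC(C)(C)[Si](C)(C)OC/C=C(/[Sn](CCCC)(CCCC)CCCC)CO | intermediate
25 | (E)-4-[(tert-butyldimethylsilyl)oxy]-2-iodobut-2-en-1-ol | CC(C)(C)[Si](C)(C)OC/C=C(/I)CO | intermediate
26 | C12 alkyllithium from 21 | C=C1CC[C@@H]2C(C)(C)C[C@@H](O[Si](CC)(CC)CC)C[C@@]2(C)[C@@H]1CC[Li] | intermediate (not isolated)
27 | lithium B-alkyl-B-methoxy-9-borabicyclo[3.3.1]nonane borate from 26 | C=C1CC[C@@H]2C(C)(C)C[C@@H](O[Si](CC)(CC)CC)C[C@@]2(C)[C@@H]1CC[B-]1(OC)C2CCCC1CCC2.[Li+] | intermediate (not isolated)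
28 | (2R,5R,9R,10R,13Z)-15-[(tert-butyldimethylsilyl)oxy]-2-[(triethylsilyl)oxy]labda-8(17),13-dien-16-ol | C=C1CC[C@@H]2C(C)(C)C[C@@H](O[Si](CC)(CC)CC)C[C@@]2(C)[C@@H]1CC/C(=C/CO[Si](C)(C)C(C)(C)C)CO | intermediate
29 | 16-acetate of 28 | C=C1CC[C@@H]2C(C)(C)C[C@@H](O[Si](CC)(CC)CC)C[C@@]2(C)[C@@H]1CC/C(=C/CO[Si](C)(C)C(C)(C)C)COC(C)=O | intermediate
30 | (2R,5R,9R,10R,13Z)-16-acetoxylabda-8(17),13-diene-2,15-diol | C=C1CC[C@@H]2C(C)(C)C[C@@H](O)C[C@@]2(C)[C@@H]1CC/C(=C/CO)COC(C)=O | intermediate
31 | (2R,5R,9R,10R,13Z)-16-acetoxy-2-hydroxylabda-8(17),13-dien-15-al | C=C1CC[C@@H]2C(C)(C)C[C@@H](O)C[C@@]2(C)[C@@H]1CC/C(=C/C=O)COC(C)=O | intermediate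
32 | (2R,5R,9R,10R,13Z)-16-acetoxy-2-hydroxylabda-8(17),13-dien-15-oic acid | C=C1CC[C@@H]2C(C)(C)C[C@@H](O)C[C@@]2(C)[C@@H]1CC/C(=C/C(=O)O)COC(C)=O | target

## Step count and least certain steps

Total: 23 steps. Longest linear sequence: 19 steps (from 3 through steps 2–15 and 19–23). The diene branch is 1 step and the side-chain branch 3 steps.

**Step 6 (key step).**
- What may go wrong: failure to engage the two congested termini, so that 1,2-addition of the silyl enol ether to the formyl carbon or simple decomposition of the diene takes over. Weak facial discrimination, because a β,β-disubstituted enal may not sit in the catalyst pocket as simpler enals do. Ionisation of the dioxolane by the acid. Loss of the C5/C10 relation if a zwitterionic intermediate rotates before closing. The last is partly correctable, since C5 is α to the aldehyde and the trans arrangement should be favoured at equilibrium.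
- Fallback: setting out from 2 and 8, the cycloaddition is run with the achiral mixed Lewis acid AlBr3/AlMe3 in toluene/CH2Cl2, the established method for hindered silyloxydienes and β,β-disubstituted dienophiles. This gives 9 together with its mirror image, the enantiomeric cycloadduct F1, as a racemate. The two are separated by preparative chromatography on a cellulose tris(3,5-dimethylphenylcarbamate) stationary phase, and 9 re-enters the route at step 7.

**Step 8 (with its sequel, step 9).**
- What may go wrong: slow or reversible addition at the neopentyl enolate carbon C9, with retro-aldol on work-up or proton transfer from the enolisable aldehyde 12. Elimination in step 9 towards C12 instead of C9.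
- Fallback: setting out from 11, the same lithium enolate is alkylated with tert-butyl bromoacetate (LiN(i-Pr)2, THF/DMPU) to the alkylated enone F2, chain anti to the C10 methyl. Hydrogenation of C6=C7 (H2, Pd/C) gives the 9-epi keto ester F3. Equilibration with NaOMe in MeOH and separation gives the keto ester F4 with the C9 configuration of 32, with F3 recycled. Methylenation with Zn/CH2Br2/TiCl4, which spares the ester and is not basic, gives the methylene ester F5. LiAlH4 gives the primary alcohol F6, and Bu4NF returns the material to the route at 18. This path depends on a C9 equilibrium of uncertain position, which is why it is not the main line.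

**Step 10.**
- What may go wrong: partial saturation of the C2=C3 enol ether, hydrogenolysis of the allylic C12–O bond before C9=C11 is reduced, or hydrogen delivery to the other face of C9 if the catalyst first moves the double bond to C11=C12.
- Fallback: setting out from 15, both enone double bonds are reduced by conjugate hydride transfer from [(Ph3P)CuH]6 (monovalent copper) with PhMe2SiH as the stoichiometric hydride. The resulting C8–C9 enolate is released with Bu4NF and protonated kinetically at −78 °C by 2,6-di-tert-butylphenol from the face opposite the C10 methyl. The product is 16 itself, so the route is rejoined there without any new isolated compound.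

**Step 19.**
- What may go wrong: incomplete iodine–lithium exchange or Wurtz-type coupling, slow transmetalation of the borate, or β-hydride elimination from the alkylpalladium intermediate, each leading to reduced or eliminated C12 products.
- Fallback: setting out from 21, the iodide is displaced by dilithiated propargyl alcohol (n-BuLi, THF/DMPU) to the alkynol F7. trans-Hydroalumination with NaAlH2(OCH2CH2OMe)2 and iodination at −78 °C give the (Z)-3-iodo allylic alcohol F8, iodine on C13 and cis to C15. TBSCl and imidazole give the silyl ether F9. Stille coupling of F9 with (tributylstannyl)methanol and Pd(PPh3)4 (zerovalent palladium) in dioxane at 80 °C installs C16 as the hydroxymethyl group and returns the material to the route at 28. This detour also removes the reliance on the site-selective silylation of step 17.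

Further compounds

F1 | step 6 | (1R,6R)-enantiomer of cycloadduct 9 | O=C[C@H]1C(C)(C)C=C(O[Si](C(C)C)(C(C)C)C(C)C)C[C@]1(C)CC2(C)OCCO2
F2 | step 8 | tert-butyl ester of the C9-alkylated enone (chain anti to the C10 methyl) | O=C1C=C[C@@H]2C(C)(C)C=C(O[Si](C(C)C)(C(C)C)C(C)C)C[C@@]2(C)[C@H]1CC(=O)OC(C)(C)C
F3 | step 8 | 9-epi saturated keto ester | O=C1CC[C@@H]2C(C)(C)C=C(O[Si](C(C)C)(C(C)C)C(C)C)C[C@@]2(C)[C@H]1CC(=O)OC(C)(C)C
F4 | step 8 | saturated keto ester with the C9 configuration of 32 | O=C1CC[C@@H]2C(C)(C)C=C(O[Si](C(C)C)(C(C)C)C(C)C)C[C@@]2(C)[C@@H]1CC(=O)OC(C)(C)C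
F5 | step 8 | 8(17)-methylene tert-butyl ester | C=C1CC[C@@H]2C(C)(C)C=C(O[Si](C(C)C)(C(C)C)C(C)C)C[C@@]2(C)[C@@H]1CC(=O)OC(C)(C)C
F6 | step 8 | 8(17)-methylene C12 alcohol with C2=C3 silyl enol ether | C=C1CC[C@@H]2C(C)(C)C=C(O[Si](C(C)C)(C(C)C)C(C)C)C[C@@]2(C)[C@@H]1CCO
F0 | step 10 | none | none
F7 | step 19 | C12-propargylated alkynol (C13≡C14, C15 hydroxyl, C2 triethylsilyl ether) | C=C1CC[C@@H]2C(C)(C)C[C@@H](O[Si](CC)(CC)CC)C[C@@]2(C)[C@@H]1CCC#CCO
F8 | step 19 | (Z)-13-iodo allylic alcohol | C=C1CC[C@@H]2C(C)(C)C[C@@H](O[Si](CC)(CC)CC)C[C@@]2(C)[C@@H]1CC/C(I)=C/CO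
F9 | step 19 | tert-butyldimethylsilyl ether of the (Z)-13-iodo allylic alcohol | C=C1CC[C@@H]2C(C)(C)C[C@@H](O[Si](CC)(CC)CC)C[C@@]2(C)[C@@H]1CC/C(I)=C/CO[Si](C)(C)C(C)(C)C
A1 | alternative 1 | methylenecyclobutane photoadduct | C=C1C[C@@]2(C)[C@H](CCC(C)=O)C(C)(C)CC(=O)[C@@H]12
A2 | alternative 1 | 3,5,5-trimethyl-4-(3-oxobutyl)cyclohex-2-en-1-one (C4 configured as in A1) | CC1=CC(=O)CC(C)(C)[C@H]1CCC(C)=O
A3 | alternative 1 | allene (propa-1,2-diene) | C=C=C
A4 | alternative 2 | trans-fused octalin aldehyde | O=C[C@@H]1[C@H](O[Si](CC)(CC)CC)C=C[C@@H]2C(C)(C)C[C@@H](O[Si](C)(C)C(C)(C)C)C[C@@]12C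
A5 | alternative 2 | open-chain (2E,8E,10E)-trienal with C2 silyl ether and terminal dienol silyl ether | O=C/C=C(\C)C[C@H](O[Si](C)(C)C(C)(C)C)CC(C)(C)/C=C/C=C/O[Si](CC)(CC)CC
A6 | alternative 3 | ring B ketone with acetal chain on C9 and enone arm and methyl on C10 | O=C(C=C(C)C)C[C@]1(C)C(=O)CC[C@H](O[Si](CC)(CC)CC)[C@H]1CCC2OCCO2
A7 | alternative 3 | 2-methyl-4-[(triethylsilyl)oxy]cyclohex-2-en-1-one (C4 configured as in A6) | CC1=C[C@@H](O[Si](CC)(CC)CC)CCC1=O
A8 | alternative 3 | [2-(1,3-dioxolan-2-yl)ethyl]magnesium bromide | Br[Mg]CCC1OCCO1
A9 | alternative 3 | 1-bromo-4-methylpent-3-en-2-one | CC(C)=CC(=O)CBr
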